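**Retrosynthetic overview**
1. Both benzene rings are bought: ring A as 2,4-dihydroxyacetophenone 1 (C5-prenylated to 2), ring B as methyl 4-hydroxybenzoate 3 (ortho-C-prenylated to 4).
2. Disconnection 1 (C–C, central CO–CH2): Claisen condensation of the polyanion of 2 with 4, whose phenol is masked in the flask (5, then 6), gives the open diprenylated triol β-diketone 7, the presumed biogenetic precursor.
3. Disconnection 2 (C–O, the key one, last): the pyran ring is opened back to the o-prenylphenol of ring A. Forward, site-selective dehydrogenation of unprotected 7 to o-quinone methide 8 and oxa-6π electrocyclisation give glyinflanin C 9.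
4. Ring order: no carbocycle is made. The 2H-pyran ring is the only ring formed, in the final step, on ring A and not on the second o-prenylphenol of ring B.

Assumption: the target has no stereocentre and no stereogenic double bond, so it is achiral and needs no stereocontrol; salts, anions and tautomers of a numbered compound carry no number of their own.

**Route**

Step 1
Reactants: 1 2,4-dihydroxyacetophenone
Product: 2 1-[2,4-dihydroxy-5-(3-methylbut-2-en-1-yl)phenyl]ethan-1-one
Conditions: 2-methylbut-3-en-2-ol (0.6 eq), BF3·OEt2 (0.5 eq), dry dioxane, rt, 3 h; chromatography (excess 1 recovered)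
Reagents that add atoms: 2-methylbut-3-en-2-ol, CC(C)(O)C=C
Why: Friedel–Crafts C-prenylation with the dimethylallyl cation from the tertiary allylic alcohol and BF3 (the laboratory counterpart of an aromatic prenyltransferase): under acidic, non-chelating conditions the cation attacks through its primary terminus at the unhindered C5 (para to the 2-OH, ortho to the 4-OH) in preference to C3, which is flanked by two oxygens, and excess 1 with low conversion limits the 3-isomer, diprenylation and chroman closure, which are removed by chromatography.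

Step 2
Reactants: 3 methyl 4-hydroxybenzoate
Product: 4 methyl 4-hydroxy-3-(3-methylbut-2-en-1-yl)benzoate
Conditions: NaH (1.0 eq), PhMe, 0 °C; prenyl bromide (1.0 eq), rt, 18 h
Reagents that add atoms: prenyl bromide (1-bromo-3-methylbut-2-ene), CC(C)=CCBr
Why: Ortho-C-alkylation of a sodium phenoxide under heterogeneous non-polar conditions (Claisen-type C-allylation): in toluene the tightly ion-paired oxygen is shielded, so the phenoxide reacts through its ortho carbon with the primary allylic bromide and the dienone rearomatises, the two ortho positions being equivalent and the para position blocked, with the O-prenyl ether as a separable by-product.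

Step 3
Reactants: 2 1-[2,4-dihydroxy-5-(3-methylbut-2-en-1-yl)phenyl]ethan-1-one; 4 methyl 4-hydroxy-3-(3-methylbut-2-en-1-yl)benzoate
Product: 7 1-[2,4-dihydroxy-5-(3-methylbut-2-en-1-yl)phenyl]-3-[4-hydroxy-3-(3-methylbut-2-en-1-yl)phenyl]propane-1,3-dione, via silyl ether ester 5 (not isolated), via mono-TBS diketone 6 (not isolated)
Conditions: (a) 4, NaHMDS (1.0 eq), TBSCl (1.05 eq), THF, 0 °C → rt; (b) 2, LiHMDS (4.2 eq), THF, −78 → −10 °C, then solution (a), −78 °C → rt (40 °C if slow); (c) TBAF (1.2 eq), 0 °C; aq NH4Cl
Reagents that add atoms: tert-butyldimethylsilyl chloride (TBSCl), CC(C)(C)[Si](C)(C)Cl — its silyl group is present in 5 and 6 only and is absent from 7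
Why: Crossed Claisen condensation of the polylithiated, unprotected dihydroxyacetophenone (polyanion C-acylation as used for ring-A-hydroxylated flavone precursors): ester 4 would be deactivated as its phenoxide and is therefore silylated in the flask to 5, the fourth equivalent of base deprotonates the β-diketone and makes the condensation irreversible, and fluoride cleaves the aryl silyl ether of 6 before a near-neutral quench that avoids cyclodehydration to a flavone.

Step 4
Reactants: 7 1-[2,4-dihydroxy-5-(3-methylbut-2-en-1-yl)phenyl]-3-[4-hydroxy-3-(3-methylbut-2-en-1-yl)phenyl]propane-1,3-dione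
Product: 9 glyinflanin C, via ring-A o-quinone methide 8 (not isolated)
Conditions: DDQ (1.05 eq, in portions), dry PhH–dioxane, rt → 45 °C, stopped when 7 is consumed
Reagents that add atoms: none
Why: Proposed new method: the closest known reaction is the DDQ dehydrogenative cyclisation of an o-prenylphenol (benzylic hydride abstraction to an o-quinone methide, then oxa-6π electrocyclisation), and what is new is the choice between two o-prenylphenols in an unprotected β-diketone, which should succeed because the benzylic carbon of ring A is ortho to one hydroxyl and para to a second while that of ring B is ortho to a single hydroxyl, so with one equivalent of DDQ hydride loss occurs on ring A first, the (Z)-o-quinone methide 8 can close only onto the adjacent 4-oxygen to give the linear 2,2-dimethyl-2H-chromene, and the central CH2 has no vicinal C–H to be dehydrogenated.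

**Compound list**
1 | 1-(2,4-dihydroxyphenyl)ethan-1-one (2,4-dihydroxyacetophenone) | CC(=O)c1ccc(O)cc1O | starting material
2 | 1-[2,4-dihydroxy-5-(3-methylbut-2-en-1-yl)phenyl]ethan-1-one | CC(=O)c1cc(CC=C(C)C)c(O)cc1O | intermediate
3 | methyl 4-hydroxybenzoate | COC(=O)c1ccc(O)cc1 | starting material
4 | methyl 4-hydroxy-3-(3-methylbut-2-en-1-yl)benzoate | COC(=O)c1ccc(O)c(CC=C(C)C)c1 | intermediate
5 | methyl 4-[(tert-butyldimethylsilyl)oxy]-3-(3-methylbut-2-en-1-yl)benzoate (formed in the flask, step 3) | COC(=O)c1ccc(O[Si](C)(C)C(C)(C)C)c(CC=C(C)C)c1 | intermediate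
6 | 1-{4-[(tert-butyldimethylsilyl)oxy]-3-(3-methylbut-2-en-1-yl)phenyl}-3-[2,4-dihydroxy-5-(3-methylbut-2-en-1-yl)phenyl]propane-1,3-dione (formed in the flask, step 3) | CC(C)=CCc1cc(C(=O)CC(=O)c2cc(CC=C(C)C)c(O)cc2O)ccc1O[Si](C)(C)C(C)(C)C | intermediate
7 | 1-[2,4-dihydroxy-5-(3-methylbut-2-en-1-yl)phenyl]-3-[4-hydroxy-3-(3-methylbut-2-en-1-yl)phenyl]propane-1,3-dione | CC(C)=CCc1cc(C(=O)CC(=O)c2cc(CC=C(C)C)c(O)cc2O)ccc1O | intermediate
8 | 1-[6-hydroxy-3-(3-methylbut-2-en-1-ylidene)-4-oxocyclohexa-1,5-dien-1-yl]-3-[4-hydroxy-3-(3-methylbut-2-en-1-yl)phenyl]propane-1,3-dione, exocyclic C=C Z (vinyl cis to ring C=O); formed in the flask, step 4 | CC(C)=C/C=C1\C(=O)C=C(O)C(C(=O)CC(=O)c2ccc(O)c(CC=C(C)C)c2)=C1 | intermediate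
9 | glyinflanin C, 1-(7-hydroxy-2,2-dimethyl-2H-chromen-6-yl)-3-[4-hydroxy-3-(3-methylbut-2-en-1-yl)phenyl]propane-1,3-dione (achiral) | CC(C)=CCc1cc(C(=O)CC(=O)c2cc3c(cc2O)OC(C)(C)C=C3)ccc1O | target

**Totals**
Total steps: 4. Longest linear sequence: 3 (1 → 2 → 7 → 9, or 3 → 4 → 7 → 9).

**Three steps most likely to fail**

Step 4 (site selectivity of the DDQ cyclisation; tolerance of the free β-diketone). The risks are cyclisation on ring B, double cyclisation, or attack on the diketone. The fallback closes the pyran ring before the C–C coupling, when only one prenyl group is present. It sets out from 2: DDQ (1.1 eq) in refluxing benzene dehydrogenates 2 to the o-quinone methide 1-[6-hydroxy-3-(3-methylbut-2-en-1-ylidene)-4-oxocyclohexa-1,5-dien-1-yl]ethan-1-one F1 (not isolated), which electrocyclises to 1-(7-hydroxy-2,2-dimethyl-2H-chromen-6-yl)ethan-1-one F2. The dilithio derivative of F2 (LiHMDS, 3.2 eq, THF, −78 °C) is condensed with 5, made in the flask from 4 as in step 3, to give O-tert-butyldimethylsilyl-glyinflanin C F3. TBAF added before work-up cleaves F3, so the fallback comes back to the route at 9.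

Step 3 (one-pot silylation, polyanion Claisen, desilylation). The risks are loss of the silyl group to methoxide, which stalls the ester as its phenoxide, and sluggish addition of the aggregated polyanion. The fallback replaces the reversible ester condensation by kinetic C-acylation with an isolated aroyl chloride at −78 °C, where no alkoxide is formed. It sets out from 4: LiOH in THF–H2O gives 4-hydroxy-3-(3-methylbut-2-en-1-yl)benzoic acid F4. TBSCl (2.2 eq) and imidazole in DMF give tert-butyldimethylsilyl 4-[(tert-butyldimethylsilyl)oxy]-3-(3-methylbut-2-en-1-yl)benzoate F5. Oxalyl chloride with catalytic DMF in CH2Cl2 converts the silyl ester directly, without free HCl that could add to the prenyl alkene, into 4-[(tert-butyldimethylsilyl)oxy]-3-(3-methylbut-2-en-1-yl)benzoyl chloride F6. F6 (1.0 eq) added at −78 °C to the polyanion of 2 (LiHMDS, 4.2 eq, THF) gives 6, where the fallback comes back to the route; TBAF then gives 7 as in step 3.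

Step 1 (C5 versus C3 prenylation, low yield, chroman by-products). If the 5-isomer cannot be obtained or separated in usable amounts, the prenyl group is placed by halogenation and cross-coupling instead of Friedel–Crafts alkylation. The fallback sets out from 1: NBS (1.0 eq) in MeCN at 0 °C brominates para to the chelated 2-OH to give 1-(5-bromo-2,4-dihydroxyphenyl)ethan-1-one F7. Stille coupling of F7 with tributyl(3-methylbut-2-en-1-yl)stannane (Pd(PPh3)4, DMF, 90 °C) attaches the prenyl group through its CH2 terminus and comes back to the route at 2.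

**Further compounds**
F1 | step 4 | 1-[6-hydroxy-3-(3-methylbut-2-en-1-ylidene)-4-oxocyclohexa-1,5-dien-1-yl]ethan-1-one (Z, not isolated) | CC(C)=C/C=C1\C(=O)C=C(O)C(C(C)=O)=C1
F2 | step 4 | 1-(7-hydroxy-2,2-dimethyl-2H-chromen-6-yl)ethan-1-one | CC(=O)c1cc2c(cc1O)OC(C)(C)C=C2
F3 | step 4 | O-tert-butyldimethylsilyl-glyinflanin C | CC(C)=CCc1cc(C(=O)CC(=O)c2cc3c(cc2O)OC(C)(C)C=C3)ccc1O[Si](C)(C)C(C)(C)C
F4 | step 3 | 4-hydroxy-3-(3-methylbut-2-en-1-yl)benzoic acid | CC(C)=CCc1cc(C(=O)O)ccc1O
F5 | step 3 | tert-butyldimethylsilyl 4-[(tert-butyldimethylsilyl)oxy]-3-(3-methylbut-2-en-1-yl)benzoate | CC(C)=CCc1cc(C(=O)O[Si](C)(C)C(C)(C)C)ccc1O[Si](C)(C)C(C)(C)C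
F6 | step 3 | 4-[(tert-butyldimethylsilyl)oxy]-3-(3-methylbut-2-en-1-yl)benzoyl chloride | CC(C)=CCc1cc(C(=O)Cl)ccc1O[Si](C)(C)C(C)(C)C
F7 | step 1 | 1-(5-bromo-2,4-dihydroxyphenyl)ethan-1-one | CC(=O)c1cc(Br)c(O)cc1O
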